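**Strategy.** The dihydrofuran ring is cut at both bonds to C2, the lone sp3 carbon lying between O1 and the benzylic methylene C3. C7a–O1 and C3a–C3 are traced back to an ortho-quinone methide of the acylphloroglucinol ring. C2 comes from the carbon of a keto-stabilised sulfonium ylide whose acyl group is the side chain, one methylene short. One base-mediated [4+1] annulation under a chiral hydrogen-bond catalyst forms both bonds, the five-membered ring and the only stereocentre. Its precursor is a 4-hydroxy-3-(tosylmethyl)acetophenone with both phenols ortho to the acetyl group capped as MOM ethers, so only the oxygen para to the acetyl group can become O1. Methylenation, deprotection and methylene bridging of C7 to the pyrone follow.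

Key step: step 11

Assumption: the sense of induction of the catalyst in step 11, 1,1'-(trans-cyclohexane-1,2-diyl)bis{3-[3,5-bis(trifluoromethyl)phenyl]urea}, cannot be predicted with certainty; whichever antipode delivers (2R)-18 in a pilot run is used.

Remark: C2 is R in 18, 19, 20 and 27, because O1 outranks the acyl or vinyl carbon, which outranks C3, in all four.

Remark: the benzylic sulfone is put in place while the oxygen para to the acetyl group is still silylated, so ortho-quinone methide 16 arises for the first time in step 11.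

Step 1
Reactants: 1 2,4,6-trihydroxyacetophenone
Product: 2 1-{2,6-dihydroxy-4-[tri(propan-2-yl)silyloxy]phenyl}ethan-1-one
Conditions: TIPSCl (1.05 equiv), imidazole, DMF, 0 °C
Reagents that add atoms: chlorotri(propan-2-yl)silane (TIPSCl), CC(C)[Si](Cl)(C(C)C)C(C)C
Why: Regioselective O-silylation, since the para hydroxyl is the most acidic and least hindered one and is not tied up in a hydrogen bond to the acetyl carbonyl, so one equivalent of a bulky silyl chloride should take it first.

Step 2
Reactants: 2 1-{2,6-dihydroxy-4-[tri(propan-2-yl)silyloxy]phenyl}ethan-1-one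
Product: 4 3-acetyl-2,4-dihydroxy-6-[tri(propan-2-yl)silyloxy]benzaldehyde, via aryl iminium chloride 3 (not isolated)
Conditions: POCl3 (1.2 equiv), DMF (1.5 equiv), EtOAc, 0 °C → rt; then aq NaOAc, rt
Reagents that add atoms: N,N-dimethylformamide, CN(C)C=O; water, O
Why: Vilsmeier–Haack formylation by the small chloroiminium electrophile at one of the two equivalent free carbons of the phloroglucinol-type ring, which should stop after one substitution because the iminium group deactivates the ring, while the acetyl group held between two hydrogen-bonded hydroxyls and the hindered aryl silyl ether should not react.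

Step 3
Reactants: 4 3-acetyl-2,4-dihydroxy-6-[tri(propan-2-yl)silyloxy]benzaldehyde
Product: 5 3-acetyl-2,4-bis(methoxymethoxy)-6-[tri(propan-2-yl)silyloxy]benzaldehyde
Conditions: NaH (2.3 equiv), MOMCl (3 equiv), DMF, 0 °C → rt
Reagents that add atoms: chloromethyl methyl ether (MOMCl), COCCl
Why: Williamson-type O-alkylation of both hydrogen-bonded phenols as their sodium phenoxides, with NaH chosen because the hydroxyl held between two carbonyl groups needs full deprotonation and with a solvent that cannot condense with the aldehyde.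

Step 4
Reactants: 5 3-acetyl-2,4-bis(methoxymethoxy)-6-[tri(propan-2-yl)silyloxy]benzaldehyde
Product: 6 1-{3-(hydroxymethyl)-2,6-bis(methoxymethoxy)-4-[tri(propan-2-yl)silyloxy]phenyl}ethan-1-one
Conditions: NaBH4 (0.6 equiv), MeOH/THF, −40 °C; aq NH4Cl
Reagents that add atoms: none
Why: Chemoselective borohydride reduction of the aldehyde, which should be far faster than that of the methyl ketone twisted between two ortho ethers, run cold in methanol so that the alkoxide is protonated before the bulky silyl group can migrate to it.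

Step 5
Reactants: 6 1-{3-(hydroxymethyl)-2,6-bis(methoxymethoxy)-4-[tri(propan-2-yl)silyloxy]phenyl}ethan-1-one; 7 sodium 4-methylbenzenesulfinate
Product: 9 1-{2,6-bis(methoxymethoxy)-3-[(4-methylbenzenesulfonyl)methyl]-4-[tri(propan-2-yl)silyloxy]phenyl}ethan-1-one, via benzylic mesylate 8 (not isolated)
Conditions: Ms2O (1.2 equiv), i-Pr2NEt, CH2Cl2, −30 °C; then 7 (3 equiv), DMF, −30 °C → rt
Reagents that add atoms: none
Why: Sulfonate activation of the primary benzylic alcohol followed by S-alkylation of the sulfinate (benzylic nucleophilic substitution), which should be fast at this electron-rich benzylic carbon and cannot pass through a quinone methide because the neighbouring oxygen is still silylated.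

Step 6
Reactants: 9 1-{2,6-bis(methoxymethoxy)-3-[(4-methylbenzenesulfonyl)methyl]-4-[tri(propan-2-yl)silyloxy]phenyl}ethan-1-one
Product: 10 1-{4-hydroxy-2,6-bis(methoxymethoxy)-3-[(4-methylbenzenesulfonyl)methyl]phenyl}ethan-1-one
Conditions: n-Bu4NF (1.1 equiv), AcOH (1.5 equiv), THF, 0 °C
Reagents that add atoms: none
Why: Fluoride-mediated desilylation of the aryl silyl ether, buffered with acetic acid so that the phenol is released in protonated form and does not expel sulfinate, while the MOM acetals and the sulfone are inert to fluoride.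

Step 7
Reactants: 11 6-methylhept-5-en-2-one
Product: 12 trimethyl[(6-methylhepta-1,5-dien-2-yl)oxy]silane
Conditions: LiN(iPr)2, Me3SiCl (in situ quench), THF, −78 °C
Reagents that add atoms: chlorotrimethylsilane, C[Si](C)(C)Cl
Why: Kinetic enolisation by the hindered amide base removes a methyl proton, and immediate silyl trapping fixes the less substituted enol ether (kinetic silyl enol ether formation).

Step 8
Reactants: 12 trimethyl[(6-methylhepta-1,5-dien-2-yl)oxy]silane
Product: 13 1-bromo-6-methylhept-5-en-2-one
Conditions: NBS, NaHCO3, THF, −78 °C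
Reagents that add atoms: N-bromosuccinimide, O=C1CCC(=O)N1Br
Why: Electrophilic bromination of the silyl enol ether, which at low temperature should be far faster than attack on the isolated trisubstituted alkene and places bromine at C1 only.

Step 9
Reactants: 13 1-bromo-6-methylhept-5-en-2-one
Product: 14 dimethyl(6-methyl-2-oxohept-5-en-1-yl)sulfonium bromide
Conditions: Me2S, acetone, rt
Reagents that add atoms: dimethyl sulfide, CSC
Why: SN2 S-alkylation of dimethyl sulfide by the activated primary alpha-bromo ketone, with the salt expected to crystallise away from any secondary bromide isomer.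

Step 10
Reactants: 14 dimethyl(6-methyl-2-oxohept-5-en-1-yl)sulfonium bromide
Product: 15 dimethylsulfonium 6-methyl-2-oxohept-5-en-1-ylide
Conditions: NaOH (2 M aq), CH2Cl2, 0 °C; organic layer dried and used at once
Reagents that add atoms: none
Why: Deprotonation of the acidic alpha-sulfonium ketone gives the carbonyl-stabilised ylide, obtained halide-free so that bromide does not compete for the hydrogen-bond catalyst in the next step.

Step 11
Reactants: 10 1-{4-hydroxy-2,6-bis(methoxymethoxy)-3-[(4-methylbenzenesulfonyl)methyl]phenyl}ethan-1-one; 15 dimethylsulfonium 6-methyl-2-oxohept-5-en-1-ylide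
Product: 18 1-[(2R)-5-acetyl-4,6-bis(methoxymethoxy)-2,3-dihydro-1-benzofuran-2-yl]-5-methylhex-4-en-1-one, via ortho-quinone methide 16 (not isolated), via sulfonium phenoxide betaine 17 (not isolated)
Conditions: Cs2CO3 (1.5 equiv), chiral bis-urea (10 mol%), CH2Cl2, −20 → 0 °C
Reagents that add atoms: none
Why: Cs2CO3 deprotonates the phenol of 10 and p-toluenesulfinate is expelled to give ortho-quinone methide 16; the ylide carbon of 15 adds to the exocyclic methylene (new C2–C3 bond), restoring the aromatic ring as phenoxide–sulfonium betaine 17, whose phenoxide then displaces dimethyl sulfide (new O1–C2 bond). The closest known reaction type is the formal [4+1] annulation of ortho-quinone methides released from 2-(sulfonylmethyl)phenols with carbonyl-stabilised sulfonium ylides, which is also known in hydrogen-bond-catalysed asymmetric form. The dihydrofuran closes by a 5-exo-tet SN2 displacement with inversion at the sulfonium-bearing carbon. C2 is the only new stereocentre; because the doubly activated C–H of 17 should epimerise quickly by proton transfer, its configuration is expected to be decided in the ring closure, where the chiral bis-urea bound to the phenoxide and ketone oxygens lets one betaine epimer cyclise faster (dynamic kinetic control), the catalyst antipode being chosen to give 2R. The step needs regiocontrol, which the two MOM ethers secure because the para oxygen is the only free one flanking the methylene, and it needs the alpha-aryloxy ketone of 18 to keep its configuration, which mild carbonate, low temperature and prompt work-up should ensure.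

Step 12
Reactants: 18 1-[(2R)-5-acetyl-4,6-bis(methoxymethoxy)-2,3-dihydro-1-benzofuran-2-yl]-5-methylhex-4-en-1-one
Product: 19 1-[(2R)-4,6-bis(methoxymethoxy)-2-(6-methylhepta-1,5-dien-2-yl)-2,3-dihydro-1-benzofuran-5-yl]ethan-1-one
Conditions: Cp2TiMe2 (2 equiv), PhMe/THF, 65 °C, dark
Reagents that add atoms: dimethyltitanocene (Cp2TiMe2), [CH3-].[CH3-].[Ti+4].c1cc[cH-]c1.c1cc[cH-]c1
Why: Petasis methylenation, in which thermally formed Cp2Ti=CH2 converts the unhindered aliphatic ketone by [2+2] addition and cycloreversion without enolate formation, so C2 should keep its configuration, while the aryl ketone twisted between two ortho ethers should react much more slowly.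

Step 13
Reactants: 19 1-[(2R)-4,6-bis(methoxymethoxy)-2-(6-methylhepta-1,5-dien-2-yl)-2,3-dihydro-1-benzofuran-5-yl]ethan-1-one
Product: 20 1-[(2R)-4,6-dihydroxy-2-(6-methylhepta-1,5-dien-2-yl)-2,3-dihydro-1-benzofuran-5-yl]ethan-1-one
Conditions: HCl (1.25 M in MeOH), 0 °C → rt
Reagents that add atoms: none
Why: Acid-catalysed acetal methanolysis removes both MOM groups, helped by the ortho acetyl group, under conditions mild enough that the allylic aryl ether at C2 and the two alkenes should not ionise or add HCl.

Step 14
Reactants: 21 methyl 3-oxopentanoate; 22 N-methoxy-N-methylpropanamide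
Product: 23 methyl 4-methyl-3,5-dioxoheptanoate
Conditions: LiN(iPr)2 (2.2 equiv), THF, 0 °C; then 22, −78 → 0 °C; aq HCl
Reagents that add atoms: none
Why: Claisen-type gamma-acylation of the beta-keto ester dianion at its more reactive C4 carbanion, with the Weinreb amide giving a stable tetrahedral adduct that prevents over-addition.

Step 15
Reactants: 23 methyl 4-methyl-3,5-dioxoheptanoate
Product: 24 6-ethyl-4-hydroxy-5-methyl-2H-pyran-2-one
Conditions: DBU (1.1 equiv), PhMe, reflux; then aq HCl
Reagents that add atoms: none
Why: Base-mediated enol lactonisation, in which the C5 enol oxygen attacks the ester intramolecularly and methanol is lost to give the 4-hydroxy-2-pyranone.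

Step 16
Reactants: 24 6-ethyl-4-hydroxy-5-methyl-2H-pyran-2-one; 20 1-[(2R)-4,6-dihydroxy-2-(6-methylhepta-1,5-dien-2-yl)-2,3-dihydro-1-benzofuran-5-yl]ethan-1-one
Product: 27 3-{[(2R)-5-acetyl-4,6-dihydroxy-2-(6-methylhepta-1,5-dien-2-yl)-2,3-dihydro-1-benzofuran-7-yl]methyl}-6-ethyl-4-hydroxy-5-methyl-2H-pyran-2-one, via pyrone Mannich base 25 (not isolated), via methylidene pyrandione 26 (not isolated)
Conditions: [Me2N=CH2]I (1.05 equiv), MeCN, rt; then 20, 50 °C
Reagents that add atoms: N,N-dimethylmethyleneiminium iodide (Eschenmoser's salt), C=[N+](C)C.[I-]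
Why: Mannich aminomethylation of the pyrone at C3, loss of dimethylamine to the methylidene pyrandione and Friedel–Crafts-type Michael addition of C7, the only free ring carbon of the acylphloroglucinol, with the Mannich base formed completely beforehand so that the symmetrical bis-pyrone is suppressed.

**Compound list**

1 | 2,4,6-trihydroxyacetophenone | CC(=O)c1c(O)cc(O)cc1O | starting material
2 | 1-{2,6-dihydroxy-4-[tri(propan-2-yl)silyloxy]phenyl}ethan-1-one | CC(=O)c1c(O)cc(O[Si](C(C)C)(C(C)C)C(C)C)cc1O | intermediate
3 | N-({3-acetyl-2,4-dihydroxy-6-[tri(propan-2-yl)silyloxy]phenyl}methylidene)-N-methylmethanaminium chloride | C[N+](C)=Cc1c(O)c(C(C)=O)c(O)cc1O[Si](C(C)C)(C(C)C)C(C)C.[Cl-] | intermediate (not isolated)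
4 | 3-acetyl-2,4-dihydroxy-6-[tri(propan-2-yl)silyloxy]benzaldehyde | O=Cc1c(O)c(C(C)=O)c(O)cc1O[Si](C(C)C)(C(C)C)C(C)C | intermediate
5 | 3-acetyl-2,4-bis(methoxymethoxy)-6-[tri(propan-2-yl)silyloxy]benzaldehyde | O=Cc1c(OCOC)c(C(C)=O)c(OCOC)cc1O[Si](C(C)C)(C(C)C)C(C)C | intermediate
6 | 1-{3-(hydroxymethyl)-2,6-bis(methoxymethoxy)-4-[tri(propan-2-yl)silyloxy]phenyl}ethan-1-one | OCc1c(OCOC)c(C(C)=O)c(OCOC)cc1O[Si](C(C)C)(C(C)C)C(C)C | intermediate
7 | sodium 4-methylbenzenesulfinate | Cc1ccc(S(=O)[O-])cc1.[Na+] | starting material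
8 | {3-acetyl-2,4-bis(methoxymethoxy)-6-[tri(propan-2-yl)silyloxy]phenyl}methyl methanesulfonate | CS(=O)(=O)OCc1c(OCOC)c(C(C)=O)c(OCOC)cc1O[Si](C(C)C)(C(C)C)C(C)C | intermediate (not isolated)
9 | 1-{2,6-bis(methoxymethoxy)-3-[(4-methylbenzenesulfonyl)methyl]-4-[tri(propan-2-yl)silyloxy]phenyl}ethan-1-one | CC(=O)c1c(OCOC)cc(O[Si](C(C)C)(C(C)C)C(C)C)c(CS(=O)(=O)c2ccc(C)cc2)c1OCOC | intermediate
10 | 1-{4-hydroxy-2,6-bis(methoxymethoxy)-3-[(4-methylbenzenesulfonyl)methyl]phenyl}ethan-1-one | CC(=O)c1c(OCOC)cc(O)c(CS(=O)(=O)c2ccc(C)cc2)c1OCOC | intermediate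
11 | 6-methylhept-5-en-2-one | CC(=O)CCC=C(C)C | starting material
12 | trimethyl[(6-methylhepta-1,5-dien-2-yl)oxy]silane | C=C(CCC=C(C)C)O[Si](C)(C)C | intermediate
13 | 1-bromo-6-methylhept-5-en-2-one | BrCC(=O)CCC=C(C)C | intermediate
14 | dimethyl(6-methyl-2-oxohept-5-en-1-yl)sulfonium bromide | C[S+](C)CC(=O)CCC=C(C)C.[Br-] | intermediate
15 | dimethylsulfonium 6-methyl-2-oxohept-5-en-1-ylide | C[S+](C)[CH-]C(=O)CCC=C(C)C | intermediate
16 | 4-acetyl-3,5-bis(methoxymethoxy)-6-methylidenecyclohexa-2,4-dien-1-one | C=C1C(=O)C=C(OCOC)C(C(C)=O)=C1OCOC | intermediate (not isolated)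
17 | 4-acetyl-2-[2-(dimethylsulfaniumyl)-7-methyl-3-oxooct-6-en-1-yl]-3,5-bis(methoxymethoxy)phenolate (epimerising at the sulfonium carbon) | CC(C)=CCCC(=O)C(Cc1c([O-])cc(OCOC)c(C(C)=O)c1OCOC)[S+](C)C | intermediate (not isolated)
18 | 1-[(2R)-5-acetyl-4,6-bis(methoxymethoxy)-2,3-dihydro-1-benzofuran-2-yl]-5-methylhex-4-en-1-one | CC(C)=CCCC(=O)[C@H]1Cc2c(OCOC)c(C(C)=O)c(OCOC)cc2O1 | intermediate
19 | 1-[(2R)-4,6-bis(methoxymethoxy)-2-(6-methylhepta-1,5-dien-2-yl)-2,3-dihydro-1-benzofuran-5-yl]ethan-1-one | C=C(CCC=C(C)C)[C@H]1Cc2c(OCOC)c(C(C)=O)c(OCOC)cc2O1 | intermediate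
20 | 1-[(2R)-4,6-dihydroxy-2-(6-methylhepta-1,5-dien-2-yl)-2,3-dihydro-1-benzofuran-5-yl]ethan-1-one | C=C(CCC=C(C)C)[C@H]1Cc2c(O)c(C(C)=O)c(O)cc2O1 | intermediate
21 | methyl 3-oxopentanoate | CCC(=O)CC(=O)OC | starting material
22 | N-methoxy-N-methylpropanamide | CCC(=O)N(C)OC | starting material
23 | methyl 4-methyl-3,5-dioxoheptanoate (racemic at C4, keto–enol mixture) | CCC(=O)C(C)C(=O)CC(=O)OC | intermediate
24 | 6-ethyl-4-hydroxy-5-methyl-2H-pyran-2-one | CCc1oc(=O)cc(O)c1C | intermediate
25 | 3-[(dimethylamino)methyl]-6-ethyl-4-hydroxy-5-methyl-2H-pyran-2-one | CCc1oc(=O)c(CN(C)C)c(O)c1C | intermediate (not isolated)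
26 | 6-ethyl-5-methyl-3-methylidene-2H-pyran-2,4(3H)-dione | CCC1=C(C)C(=O)C(=C)C(=O)O1 | intermediate (not isolated)
27 | 3-{[(2R)-5-acetyl-4,6-dihydroxy-2-(6-methylhepta-1,5-dien-2-yl)-2,3-dihydro-1-benzofuran-7-yl]methyl}-6-ethyl-4-hydroxy-5-methyl-2H-pyran-2-one | C=C(CCC=C(C)C)[C@H]1Cc2c(O)c(C(C)=O)c(O)c(Cc3c(O)c(C)c(CC)oc3=O)c2O1 | target

**Step count.** Total: 16 steps. Longest linear sequence: 10 steps (steps 1, 2, 3, 4, 5, 6, 11, 12, 13, 16).

**Steps most likely to fail**

1. Step 11. The catalyst may not discriminate enough in the ring closure, because an uncatalysed carbonate-driven annulation can run in parallel and the released sulfinate and carbonate can occupy the urea; the new alpha-aryloxy ketone centre could also be eroded by enolisation if the mixture is left basic. Fallback: the chirality is moved from the catalyst into the onium leaving group. Setting out from bromo ketone 13, alkylation of (2R,5R)-2,5-dimethylthiolane in acetone at rt should give (2R,5R)-2,5-dimethyl-1-(6-methyl-2-oxohept-5-en-1-yl)thiolan-1-ium bromide F1. F1 and sulfone 10 with Cs2CO3 in CH2Cl2 at −20 °C should form 1-[(2R,5R)-2,5-dimethylthiolan-1-ium-1-yl]-6-methyl-2-oxohept-5-en-1-ide F2 in the flask, which should add to the same quinone methide 16. The resulting 4-acetyl-2-{2-[(2R,5R)-2,5-dimethylthiolan-1-ium-1-yl]-7-methyl-3-oxooct-6-en-1-yl}-3,5-bis(methoxymethoxy)phenolate F3 has two epimers that should close at different rates, returning to the route at 18. The sulfide is recovered, and its antipode is taken if the sense is reversed.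

2. Step 12. The titanium carbene may also attack the aryl acetyl group, or the reaction may stall at the temperature needed, leaving the epimerisable ketone exposed to prolonged heating. Fallback: a two-stage Peterson olefination by nucleophilic addition. Setting out from 18, Me3SiCH2MgCl with CeCl3 in THF at −78 °C should add only to the unhindered aliphatic ketone without enolising it, giving 1-{(2R)-2-[2-hydroxy-6-methyl-1-(trimethylsilyl)hept-5-en-2-yl]-4,6-bis(methoxymethoxy)-2,3-dihydro-1-benzofuran-5-yl}ethan-1-one F4 as a mixture of carbinol epimers. KN(SiMe3)2 in THF at 0 °C should then bring about syn elimination of silanolate, returning to the route at 19.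

3. Step 5. The activated benzylic carbon may ionise and be captured by a neighbouring MOM oxygen or by the free ring carbon of a second molecule, and the ambident sulfinate may alkylate at oxygen. Fallback: the carbon–sulfur bond is made with a neutral thiol-level nucleophile and the sulfur is oxidised afterwards. Setting out from alcohol 6, Hata thioetherification with bis(4-methylphenyl) disulfide and n-Bu3P in THF at rt should give 1-{2,6-bis(methoxymethoxy)-3-{[(4-methylphenyl)sulfanyl]methyl}-4-[tri(propan-2-yl)silyloxy]phenyl}ethan-1-one F5. Oxidation with H2O2 and catalytic (NH4)6Mo7O24 in EtOH at 0 °C → rt should then take the sulfide to the sulfone, returning to the route at 9.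

**Further compounds**

F1 | step 11 | (2R,5R)-2,5-dimethyl-1-(6-methyl-2-oxohept-5-en-1-yl)thiolan-1-ium bromide | C[C@@H]1CC[C@@H](C)[S+]1CC(=O)CCC=C(C)C.[Br-]
F2 | step 11 | 1-[(2R,5R)-2,5-dimethylthiolan-1-ium-1-yl]-6-methyl-2-oxohept-5-en-1-ide | C[C@@H]1CC[C@@H](C)[S+]1[CH-]C(=O)CCC=C(C)C
F3 | step 11 | 4-acetyl-2-{2-[(2R,5R)-2,5-dimethylthiolan-1-ium-1-yl]-7-methyl-3-oxooct-6-en-1-yl}-3,5-bis(methoxymethoxy)phenolate (epimers at the sulfonium-bearing carbon) | C[C@@H]1CC[C@@H](C)[S+]1C(Cc2c([O-])cc(OCOC)c(C(C)=O)c2OCOC)C(=O)CCC=C(C)C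
F4 | step 12 | 1-{(2R)-2-[2-hydroxy-6-methyl-1-(trimethylsilyl)hept-5-en-2-yl]-4,6-bis(methoxymethoxy)-2,3-dihydro-1-benzofuran-5-yl}ethan-1-one (carbinol epimers) | C[Si](C)(C)CC(O)(CCC=C(C)C)[C@H]1Cc2c(OCOC)c(C(C)=O)c(OCOC)cc2O1
F5 | step 5 | 1-{2,6-bis(methoxymethoxy)-3-{[(4-methylphenyl)sulfanyl]methyl}-4-[tri(propan-2-yl)silyloxy]phenyl}ethan-1-one | CC(=O)c1c(OCOC)cc(O[Si](C(C)C)(C(C)C)C(C)C)c(CSc2ccc(C)cc2)c1OCOC
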